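## Retrosynthetic overview

1. The target is a 7-hydroxyisoflavone (daidzein unit) whose ring B carbon C3' is bonded to C8 of a genistein unit. The last operations are a fivefold O-demethylation and, before it, a Suzuki union at the C3–C1' bond of the daidzein unit (3-iodo-7-methoxychromone plus the arylboronate of the genistein half).
2. Structural feature used: in the genistein unit the ring-fusion bond C4a–C8a of ring A is also the second C=C bond of the pyranone ring C (O1, C2, C3, C4, C4a, C8a). C5, C6, C7 and C8, with O5, O7 and the aryl group on C8, correspond to C1–C4 of a 4-arylacetoacetate.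
3. Key disconnection: C8–C8a and C5–C4a. Ring A is annulated onto a preformed 3-bromo-5-aryl-4-pyranone with a 4-aryl-1,3-bis(silyloxy)diene; the pyranone bromine carries the oxidation level of the arene, and a second bromine on the diene's aryl group is the handle for the later union.
4. Ring order: pyranone ring C of the genistein unit (from 4H-pyran-4-one), then ring A (annulation), the daidzein chromone separately (from paeonol), then coupling and demethylation.

Key step: step 6

Remark: diene 10 is written as its (1Z,3Z) isomer and the transient compounds 12 and 13 as diastereomer mixtures without configuration. The diene geometry and these stereocentres vanish in 14, so they should not affect the outcome.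

## Route

Step 1
Reactants: 1 4H-pyran-4-one
Product: 2 3,5-dibromo-4H-pyran-4-one
Conditions: Br2 (2.4 equiv), CH2Cl2, 0 to 20 °C; then Et3N, 0 °C
Reagents that add atoms: bromine, BrBr
Why: Each enone C=C bond should add bromine and the resulting 2,3-dibromide should lose HBr to Et3N, the addition–elimination α-bromination of an enone (as used for 3-bromochromones), applied to both sides of the symmetric pyranone.

Step 2
Reactants: 2 3,5-dibromo-4H-pyran-4-one (2 equiv); 3 4-methoxyphenylboronic acid
Product: 4 3-bromo-5-(4-methoxyphenyl)-4H-pyran-4-one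
Conditions: Pd(PPh3)4, Na2CO3 (2 M aq), DME, 70 °C
Reagents that add atoms: none
Why: Suzuki–Miyaura coupling at one of the two equivalent C–Br bonds; the excess of 2 should bias the statistical outcome towards mono-arylation, and unreacted 2 is recovered.

Step 3
Reactants: 5 5-bromo-2-methoxyphenylacetic acid; 6 Meldrum's acid
Product: 8 methyl 4-(5-bromo-2-methoxyphenyl)-3-oxobutanoate, via acyl Meldrum's acid 7 (not isolated)
Conditions: DCC, DMAP, CH2Cl2, 0 to 20 °C; filter; then MeOH, reflux
Reagents that add atoms: methanol, CO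
Why: Oikawa–Yonemitsu homologation: carbodiimide C-acylation of Meldrum's acid, then methanolysis with loss of acetone and CO2, should give the β-keto ester.

Step 4
Reactants: 8 methyl 4-(5-bromo-2-methoxyphenyl)-3-oxobutanoate
Product: 9 methyl (Z)-4-(5-bromo-2-methoxyphenyl)-3-(trimethylsilyloxy)but-2-enoate
Conditions: Me3SiCl, Et3N, toluene, 20 °C
Reagents that add atoms: chlorotrimethylsilane, C[Si](C)(C)Cl
Why: Soft enolisation and O-silylation of the β-keto ester (the CH2 between the two carbonyl groups is far more acidic than the benzylic CH2) should give the chelation-derived (Z)-silyl enol ether.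

Step 5
Reactants: 9 methyl (Z)-4-(5-bromo-2-methoxyphenyl)-3-(trimethylsilyloxy)but-2-enoate
Product: 10 (1Z,3Z)-4-(5-bromo-2-methoxyphenyl)-1-methoxy-1,3-bis(trimethylsilyloxy)buta-1,3-diene
Conditions: LiN(iPr)2, THF, −78 °C; Me3SiCl, −78 to 20 °C; non-aqueous work-up
Reagents that add atoms: chlorotrimethylsilane, C[Si](C)(C)Cl
Why: γ-Deprotonation of the vinylogous ester at the benzylic carbon and O-silylation of the dienolate is the standard preparation of Chan-type 1,3-bis(silyloxy)dienes; the aryl bromide should be inert to the amide base at −78 °C.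

Step 6
Reactants: 4 3-bromo-5-(4-methoxyphenyl)-4H-pyran-4-one; 10 (1Z,3Z)-4-(5-bromo-2-methoxyphenyl)-1-methoxy-1,3-bis(trimethylsilyloxy)buta-1,3-diene (1.5 equiv)
Product: 14 8-(5-bromo-2-methoxyphenyl)-5,7-dihydroxy-3-(4-methoxyphenyl)-4H-chromen-4-one, via silyloxypyrylium triflate 11 (not isolated), via 2H-pyran adduct 12 (not isolated), via bromo cycloadduct 13 (not isolated)
Conditions: 4, Me3SiOTf (1.3 equiv), CH2Cl2, 20 °C, 1 h; then 10, −78 to 20 °C; then Et3N, 20 °C; then 1 M HCl, MeOH
Reagents that add atoms: none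
Why: Proposed new method: O-silylation of 4 should give the 4-silyloxypyrylium triflate 11, electrophilic at both ring CH carbons, and diene 10 should add to it through C4, its aryl-bearing terminus and the site of its largest HOMO coefficient, forming C8–C8a in adduct 12, as silyl enol ethers and 1,3-bis(silyloxy)dienes do with the 4-silyloxybenzopyrylium triflates made from chromones. The step needs attack at the CH next to C–Br and not at the CH next to the anisyl-bearing carbon; the stronger inductive pull of bromine and its smaller bulk compared with the twisted anisyl ring should favour this, and a misdirected adduct carries no leaving group, cannot aromatise and should be separable. The first bond leaves the former ketene acetal as an O-silylated ester (a dialkoxycarbenium ion) beside the new bromine-bearing silyl enol ether, whose carbon should attack it in a 6-(enolexo)-exo-trig closure that forms C5–C4a and ring A as the formal [4+2] adduct 13; this is the stepwise polar counterpart of Brassard and Chan diene annulations of bromoquinones and of Me3SiOTf-mediated additions of silyl enol ethers to orthoesters. Ionisation of the mixed ketal at C5 should then expel methanol as Me3SiOMe, Et3N should remove HBr across C4a–C8a so that bromide supplies the oxidation level of the arene without an oxidant, and acidic methanol should cleave the silyl ethers while the 5,7-dione enolises to the resorcinol. No stereocentre remains in 14, since the transient ones of 12 and 13 are all destroyed on aromatisation. The chief hazard is 6π-electrocyclic opening of the 2H-pyran 12 to a dienal before the second bond forms, countered by keeping Me3SiOTf in excess and the temperature low until closure is complete.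

Step 7
Reactants: 14 8-(5-bromo-2-methoxyphenyl)-5,7-dihydroxy-3-(4-methoxyphenyl)-4H-chromen-4-one
Product: 15 8-(5-bromo-2-methoxyphenyl)-5,7-dimethoxy-3-(4-methoxyphenyl)-4H-chromen-4-one
Conditions: MeI (excess), K2CO3, DMF, 50 °C
Reagents that add atoms: iodomethane, CI
Why: Williamson O-methylation of both phenols; the hydrogen-bonded 5-OH needs the excess of MeI and warm DMF, and the aryl bromide should be untouched.

Step 8
Reactants: 15 8-(5-bromo-2-methoxyphenyl)-5,7-dimethoxy-3-(4-methoxyphenyl)-4H-chromen-4-one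
Product: 16 5,7-dimethoxy-3-(4-methoxyphenyl)-8-[2-methoxy-5-(4,4,5,5-tetramethyl-1,3,2-dioxaborolan-2-yl)phenyl]-4H-chromen-4-one
Conditions: B2pin2, PdCl2(dppf), KOAc, 1,4-dioxane, 90 °C
Reagents that add atoms: bis(pinacolato)diboron, CC1(C)OB(OC1(C)C)B1OC(C)(C)C(C)(C)O1
Why: Miyaura borylation of the aryl bromide, which lies para to the methoxy group and away from the hindered biaryl axis; KOAc is too weak a base to promote Suzuki homocoupling.

Step 9
Reactants: 17 paeonol (2'-hydroxy-4'-methoxyacetophenone)
Product: 18 (E)-3-(dimethylamino)-1-(2-hydroxy-4-methoxyphenyl)prop-2-en-1-one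
Conditions: DMF-DMA, toluene, 90 °C
Reagents that add atoms: N,N-dimethylformamide dimethyl acetal, COC(OC)N(C)C
Why: Condensation of the acetyl CH3 group with the amide acetal should give the (E)-enaminone; the hydrogen-bonded phenol is tolerated.

Step 10
Reactants: 18 (E)-3-(dimethylamino)-1-(2-hydroxy-4-methoxyphenyl)prop-2-en-1-one
Product: 19 3-iodo-7-methoxy-4H-chromen-4-one
Conditions: I2, CHCl3, 20 °C
Reagents that add atoms: iodine, II
Why: Gammill iodocyclisation: iodination of the enaminone α-carbon, ring closure by the phenol oxygen and loss of dimethylamine should give the 3-iodochromone.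

Step 11
Reactants: 16 the pinacol boronate from step 8; 19 3-iodo-7-methoxy-4H-chromen-4-one
Product: 20 8-[2-methoxy-5-(7-methoxy-4-oxo-4H-chromen-3-yl)phenyl]-5,7-dimethoxy-3-(4-methoxyphenyl)-4H-chromen-4-one
Conditions: Pd(PPh3)4, K2CO3 (aq), DME, 80 °C
Reagents that add atoms: none
Why: Suzuki–Miyaura coupling of a 3-iodochromone with an arylboronate, the standard isoflavone synthesis, should form the C3–C1' bond of the daidzein unit.

Step 12
Reactants: 20 8-[2-methoxy-5-(7-methoxy-4-oxo-4H-chromen-3-yl)phenyl]-5,7-dimethoxy-3-(4-methoxyphenyl)-4H-chromen-4-one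
Product: 21 5,7-dihydroxy-8-[2-hydroxy-5-(7-hydroxy-4-oxo-4H-chromen-3-yl)phenyl]-3-(4-hydroxyphenyl)-4H-chromen-4-one (target)
Conditions: BBr3 (12 equiv), CH2Cl2, −78 to 20 °C; then MeOH, H2O
Reagents that add atoms: none
Why: Lewis acid-mediated cleavage of all five aryl methyl ethers (boron complexation, then SN2 demethylation by bromide); both chromone rings should be stable to BBr3 and the target has no stereocentre.

## Compound list

1 | 4H-pyran-4-one | O=c1ccocc1 | starting material
2 | 3,5-dibromo-4H-pyran-4-one | O=c1c(Br)cocc1Br | intermediate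
3 | 4-methoxyphenylboronic acid | COc1ccc(B(O)O)cc1 | starting material
4 | 3-bromo-5-(4-methoxyphenyl)-4H-pyran-4-one | COc1ccc(-c2cocc(Br)c2=O)cc1 | intermediate
5 | 5-bromo-2-methoxyphenylacetic acid | COc1ccc(Br)cc1CC(=O)O | starting material
6 | Meldrum's acid (2,2-dimethyl-1,3-dioxane-4,6-dione) | CC1(C)OC(=O)CC(=O)O1 | starting material
7 | 5-[2-(5-bromo-2-methoxyphenyl)-1-hydroxyethylidene]-2,2-dimethyl-1,3-dioxane-4,6-dione (acyl Meldrum's acid, enol form) | COc1ccc(Br)cc1CC(O)=C1C(=O)OC(C)(C)OC1=O | intermediate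
8 | methyl 4-(5-bromo-2-methoxyphenyl)-3-oxobutanoate | COC(=O)CC(=O)Cc1cc(Br)ccc1OC | intermediate
9 | methyl (Z)-4-(5-bromo-2-methoxyphenyl)-3-(trimethylsilyloxy)but-2-enoate | COC(=O)/C=C(\O[Si](C)(C)C)Cc1cc(Br)ccc1OC | intermediate
10 | (1Z,3Z)-4-(5-bromo-2-methoxyphenyl)-1-methoxy-1,3-bis(trimethylsilyloxy)buta-1,3-diene | CO/C(O[Si](C)(C)C)=C/C(O[Si](C)(C)C)=C/c1cc(Br)ccc1OC | intermediate
11 | 3-bromo-5-(4-methoxyphenyl)-4-(trimethylsilyloxy)pyrylium trifluoromethanesulfonate | COc1ccc(-c2c[o+]cc(Br)c2O[Si](C)(C)C)cc1.[O-]S(=O)(=O)C(F)(F)F | intermediate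
12 | methyl (E)-4-(5-bromo-2-methoxyphenyl)-4-[3-bromo-5-(4-methoxyphenyl)-4-(trimethylsilyloxy)-2H-pyran-2-yl]-3-(trimethylsilyloxy)but-2-enoate (diastereomer mixture) | COC(=O)/C=C(/O[Si](C)(C)C)C(c1cc(Br)ccc1OC)C1OC=C(c2ccc(OC)cc2)C(O[Si](C)(C)C)=C1Br | intermediate
13 | 4a-bromo-8-(5-bromo-2-methoxyphenyl)-5-methoxy-3-(4-methoxyphenyl)-5,7-bis(trimethylsilyloxy)-4a,5,8,8a-tetrahydro-4H-chromen-4-one (diastereomer mixture) | COc1ccc(C2=COC3C(c4cc(Br)ccc4OC)C(O[Si](C)(C)C)=CC(OC)(O[Si](C)(C)C)C3(Br)C2=O)cc1 | intermediate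
14 | 8-(5-bromo-2-methoxyphenyl)-5,7-dihydroxy-3-(4-methoxyphenyl)-4H-chromen-4-one | COc1ccc(-c2coc3c(-c4cc(Br)ccc4OC)c(O)cc(O)c3c2=O)cc1 | intermediate
15 | 8-(5-bromo-2-methoxyphenyl)-5,7-dimethoxy-3-(4-methoxyphenyl)-4H-chromen-4-one | COc1ccc(-c2coc3c(-c4cc(Br)ccc4OC)c(OC)cc(OC)c3c2=O)cc1 | intermediate
16 | 5,7-dimethoxy-3-(4-methoxyphenyl)-8-[2-methoxy-5-(4,4,5,5-tetramethyl-1,3,2-dioxaborolan-2-yl)phenyl]-4H-chromen-4-one | COc1ccc(-c2coc3c(-c4cc(B5OC(C)(C)C(C)(C)O5)ccc4OC)c(OC)cc(OC)c3c2=O)cc1 | intermediate
17 | paeonol (2'-hydroxy-4'-methoxyacetophenone) | CC(=O)c1ccc(OC)cc1O | starting material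
18 | (E)-3-(dimethylamino)-1-(2-hydroxy-4-methoxyphenyl)prop-2-en-1-one | CN(C)/C=C/C(=O)c1ccc(OC)cc1O | intermediate
19 | 3-iodo-7-methoxy-4H-chromen-4-one | COc1ccc2c(c1)occ(I)c2=O | intermediate
20 | 8-[2-methoxy-5-(7-methoxy-4-oxo-4H-chromen-3-yl)phenyl]-5,7-dimethoxy-3-(4-methoxyphenyl)-4H-chromen-4-one | COc1ccc(-c2coc3c(-c4cc(-c5coc6cc(OC)ccc6c5=O)ccc4OC)c(OC)cc(OC)c3c2=O)cc1 | intermediate
21 | 5,7-dihydroxy-8-[2-hydroxy-5-(7-hydroxy-4-oxo-4H-chromen-3-yl)phenyl]-3-(4-hydroxyphenyl)-4H-chromen-4-one | O=c1c(-c2ccc(O)c(-c3c(O)cc(O)c4c(=O)c(-c5ccc(O)cc5)coc34)c2)coc2cc(O)ccc12 | target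

## Summary

Total step count: 12
Longest linear sequence: 8 steps (5 → 8 → 9 → 10 → 14 → 15 → 16 → 20 → 21; steps 3, 4, 5, 6, 7, 8, 11, 12)

## Steps most likely to fail

**1. Step 6 (annulation of ring A).** Several processes could divert it:
- electrocyclic opening of the 2H-pyran adduct, or loss of the silyl group from the activated ester, before the C5–C4a bond forms;
- addition of the diene at the CH next to the anisyl-bearing carbon;
- transfer of bromine as an electrophile in place of loss of HBr.

Fallback by known chemistry: it sets out from 4-methoxyphenylboronic acid 3, which supplies the isoflavone aryl group in its last operation, and from commercial 2'-hydroxy-4',6'-dimethoxyacetophenone, and it comes back to the route at 15. The acetophenone would be iodinated ortho to the phenol (BnMe3N ICl2, CaCO3, CH2Cl2/MeOH) to 2'-hydroxy-3'-iodo-4',6'-dimethoxyacetophenone F1. F1 would be coupled at the C–I bond with (5-bromo-2-methoxyphenyl)boronic acid (Pd(PPh3)4, Na2CO3, DME/H2O, 60 °C; the iodide should react before the deactivated bromide) to 1-[3-(5-bromo-2-methoxyphenyl)-2-hydroxy-4,6-dimethoxyphenyl]ethanone F2. Condensation with DMF-DMA would give (E)-1-[3-(5-bromo-2-methoxyphenyl)-2-hydroxy-4,6-dimethoxyphenyl]-3-(dimethylamino)prop-2-en-1-one F3, and I2 would close it to 8-(5-bromo-2-methoxyphenyl)-3-iodo-5,7-dimethoxy-4H-chromen-4-one F4. An iodide-selective Suzuki coupling of F4 with 3 (Pd(PPh3)4, Na2CO3, DME/H2O) would then give 15.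

**2. Step 2 (mono-arylation of the dibromide).** Over-arylation to the 3,5-diaryl compound and hydroxide-induced opening of the pyranone ring during the coupling could erode the supply of 4.

Fallback: it sets out from 1 and comes back at 4, with the halogens introduced one at a time so that no statistical step is needed. 1 would be mono-brominated (Br2, 1 equiv, CH2Cl2, 0 °C; then Et3N) to 3-bromo-4H-pyran-4-one F5. F5 would be coupled with 3 (Pd(PPh3)4, Na2CO3, DME/H2O) to 3-(4-methoxyphenyl)-4H-pyran-4-one F6. F6 would be brominated at C5 by addition–elimination (pyridinium tribromide or Br2, CH2Cl2, 0 °C; then Et3N) to give 4; the anisyl ring, deactivated by the pyranone, should react more slowly than the enol ether C=C bond.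

**3. Step 11 (union of the two chromone halves).** Protodeboronation of the electron-rich boronate, and base-induced ring opening or deiodination of the 3-iodochromone, could outrun transmetalation.

Fallback: it sets out from 15 and comes back at the target 21, building the daidzein chromone after the C–C bond by the deoxybenzoin route. 15 would undergo Pd-catalysed α-arylation with commercial 2',4'-dimethoxyacetophenone (Pd2(dba)3, Xantphos, K3PO4, toluene, 80 °C) to 8-{5-[2-(2,4-dimethoxyphenyl)-2-oxoethyl]-2-methoxyphenyl}-5,7-dimethoxy-3-(4-methoxyphenyl)-4H-chromen-4-one F7. BBr3 would cleave all six methyl ethers to 8-{5-[2-(2,4-dihydroxyphenyl)-2-oxoethyl]-2-hydroxyphenyl}-5,7-dihydroxy-3-(4-hydroxyphenyl)-4H-chromen-4-one F8. Formylative ring closure of the 2,4-dihydroxyphenyl benzyl ketone (BF3·Et2O, DMF, MeSO2Cl, 70 °C), which tolerates free phenols as in the classical genistein synthesis, would give 21.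

## Further compounds

F1 | step 6 | 2'-hydroxy-3'-iodo-4',6'-dimethoxyacetophenone | CC(=O)c1c(O)c(I)c(OC)cc1OC
F2 | step 6 | 1-[3-(5-bromo-2-methoxyphenyl)-2-hydroxy-4,6-dimethoxyphenyl]ethanone | CC(=O)c1c(O)c(-c2cc(Br)ccc2OC)c(OC)cc1OC
F3 | step 6 | (E)-1-[3-(5-bromo-2-methoxyphenyl)-2-hydroxy-4,6-dimethoxyphenyl]-3-(dimethylamino)prop-2-en-1-one | CN(C)/C=C/C(=O)c1c(O)c(-c2cc(Br)ccc2OC)c(OC)cc1OC
F4 | step 6 | 8-(5-bromo-2-methoxyphenyl)-3-iodo-5,7-dimethoxy-4H-chromen-4-one | COc1ccc(Br)cc1-c1c(OC)cc(OC)c2c(=O)c(I)coc12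
F5 | step 2 | 3-bromo-4H-pyran-4-one | O=c1ccocc1Br
F6 | step 2 | 3-(4-methoxyphenyl)-4H-pyran-4-one | COc1ccc(-c2coccc2=O)cc1
F7 | step 11 | 8-{5-[2-(2,4-dimethoxyphenyl)-2-oxoethyl]-2-methoxyphenyl}-5,7-dimethoxy-3-(4-methoxyphenyl)-4H-chromen-4-one | COc1ccc(-c2coc3c(-c4cc(CC(=O)c5ccc(OC)cc5OC)ccc4OC)c(OC)cc(OC)c3c2=O)cc1
F8 | step 11 | 8-{5-[2-(2,4-dihydroxyphenyl)-2-oxoethyl]-2-hydroxyphenyl}-5,7-dihydroxy-3-(4-hydroxyphenyl)-4H-chromen-4-one | O=C(Cc1ccc(O)c(-c2c(O)cc(O)c3c(=O)c(-c4ccc(O)cc4)coc23)c1)c1ccc(O)cc1O
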